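**Retrosynthetic overview**
1. The CH2 bridge is cut last: target 11 ⇒ ring A dienone 8 + a one-carbon iminium reagent + ring B phenol 4 (convergent final step).
2. 8 ⇒ enantioselective dearomative C-prenylation (Trost asymmetric allylic alkylation) of acylphloroglucinol 6 with prenyl acetate 7; this sets the only stereocentre.
3. 6 ⇒ 2-methylphloroglucinol 5 + hexanoyl chloride 2; 4 ⇒ phloroglucinol 1 + 2, then selective 4-O-methylation.
4. No ring is built: both six-membered rings are bought as phloroglucinols. Ring B stays aromatic, ring A is dearomatised in step 4, and the two are joined in step 5.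

Assumption: the descriptor S refers to the tautomer drawn in the given SMILES; the facial sense of the Trost ligand on this nucleophile cannot be predicted with certainty, so the enantiomer of the ligand that delivers the (4S) product is fixed by chiral HPLC/ECD of 8.

**Route**

Step 1
Reactants: 1 phloroglucinol; 2 hexanoyl chloride
Product: 3 1-(2,4,6-trihydroxyphenyl)hexan-1-one
Conditions: AlCl3 (4 equiv), PhNO2–CH2Cl2, 0 °C → 45 °C; then ice/1 M HCl
Reagents that add atoms: none
Why: Friedel–Crafts C-acylation of the symmetric, very electron-rich triol gives a single mono-ketone (any aryl ester formed first undergoes Fries rearrangement), and the new ketone deactivates the ring against a second acylation.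

Step 2
Reactants: 3 1-(2,4,6-trihydroxyphenyl)hexan-1-one
Product: 4 1-(2,6-dihydroxy-4-methoxyphenyl)hexan-1-one
Conditions: Me2SO4 (1.0 equiv), K2CO3 (1.0 equiv), acetone, rt → 40 °C
Reagents that add atoms: dimethyl sulfate, COS(=O)(=O)OC
Why: Williamson O-methylation in which the 4-OH para to the ketone is the most acidic hydroxyl and the only one not deactivated by hydrogen bonding to the carbonyl, so one equivalent of the hard electrophile methylates it selectively.

Step 3
Reactants: 5 2-methylphloroglucinol; 2 hexanoyl chloride
Product: 6 1-(2,4,6-trihydroxy-3-methylphenyl)hexan-1-one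
Conditions: AlCl3 (4 equiv), PhNO2–CH2Cl2, 0 °C → 45 °C; then ice/1 M HCl
Reagents that add atoms: none
Why: Friedel–Crafts acylation in which the two free ring positions of 5 are equivalent, so only one regioisomer can form.

Step 4
Reactants: 6 1-(2,4,6-trihydroxy-3-methylphenyl)hexan-1-one; 7 prenyl acetate
Product: 8 (4S)-2-hexanoyl-3,5-dihydroxy-4-methyl-4-(3-methylbut-2-en-1-yl)cyclohexa-2,5-dien-1-one
Conditions: Pd2(dba)3·CHCl3 (2.5 mol%), DACH-phenyl Trost ligand (7.5 mol%, enantiomer giving (4S)-8), 7 (1.0 equiv), Et3N (2.2 equiv), CH2Cl2, 0 °C → rt; 1 M HCl work-up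
Reagents that add atoms: none
Why: Dearomative Trost asymmetric allylic alkylation (Tsuji–Trost) in which the phenolate attacks the unsubstituted terminus of the (1,1-dimethylallyl)palladium cation through its methyl-bearing carbon (the most nucleophilic carbon of an alkylphloroglucinolate, O-prenylation being reversible under zerovalent palladium), and the chiral pocket of the ligand selects one enantiotopic face of the planar anion to set the quaternary (S) centre.

Step 5
Reactants: 8 (4S)-2-hexanoyl-3,5-dihydroxy-4-methyl-4-(3-methylbut-2-en-1-yl)cyclohexa-2,5-dien-1-one; 4 1-(2,6-dihydroxy-4-methoxyphenyl)hexan-1-one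
Product: 11 (4S)-2-hexanoyl-6-[(3-hexanoyl-2,4-dihydroxy-6-methoxyphenyl)methyl]-3,5-dihydroxy-4-methyl-4-(3-methylbut-2-en-1-yl)cyclohexa-2,5-dien-1-one (the target), via Mannich base 9 (not isolated), via methylidene trione 10 (not isolated)
Conditions: N,N-dimethylmethyleneiminium iodide (Eschenmoser's salt, 1.05 equiv), MeCN, 0 °C → rt, 1 h; then 4 (2.0 equiv), 70 °C
Reagents that add atoms: Eschenmoser's salt (N,N-dimethylmethyleneiminium iodide), C[N+](C)=C.[I-]
Why: Mannich aminomethylation of the only free enolic carbon of 8, E1cB loss of dimethylamine to the Knoevenagel-type methylidene trione and Friedel–Crafts-type conjugate addition of phenol 4 (its two free positions are equivalent) forge the CH2 bridge, while the quaternary stereocentre carries no hydrogen and is untouched.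

**Compound list**
1 | phloroglucinol (benzene-1,3,5-triol) | Oc1cc(O)cc(O)c1 | starting material
2 | hexanoyl chloride | CCCCCC(Cl)=O | starting material
3 | 1-(2,4,6-trihydroxyphenyl)hexan-1-one | CCCCCC(=O)c1c(O)cc(O)cc1O | intermediate
4 | 1-(2,6-dihydroxy-4-methoxyphenyl)hexan-1-one | CCCCCC(=O)c1c(O)cc(OC)cc1O | intermediate
5 | 2-methylphloroglucinol (2-methylbenzene-1,3,5-triol) | Cc1c(O)cc(O)cc1O | starting material
6 | 1-(2,4,6-trihydroxy-3-methylphenyl)hexan-1-one | CCCCCC(=O)c1c(O)cc(O)c(C)c1O | intermediate
7 | prenyl acetate (3-methylbut-2-en-1-yl acetate) | CC(=O)OCC=C(C)C | starting material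
8 | (4S)-2-hexanoyl-3,5-dihydroxy-4-methyl-4-(3-methylbut-2-en-1-yl)cyclohexa-2,5-dien-1-one | CCCCCC(=O)C1=C(O)[C@@](C)(CC=C(C)C)C(O)=CC1=O | intermediate
9 | (4S)-6-[(dimethylamino)methyl]-2-hexanoyl-3,5-dihydroxy-4-methyl-4-(3-methylbut-2-en-1-yl)cyclohexa-2,5-dien-1-one (Mannich base, present in the flask as its hydroiodide) | CCCCCC(=O)C1=C(O)[C@@](C)(CC=C(C)C)C(O)=C(CN(C)C)C1=O | intermediate
10 | (4R)-2-hexanoyl-3-hydroxy-4-methyl-6-methylidene-4-(3-methylbut-2-en-1-yl)cyclohex-2-ene-1,5-dione (same spatial arrangement as in 8; the descriptor changes only because the CIP priorities change) | CCCCCC(=O)C1=C(O)[C@@](C)(CC=C(C)C)C(=O)C(=C)C1=O | intermediate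
11 | (4S)-2-hexanoyl-6-[(3-hexanoyl-2,4-dihydroxy-6-methoxyphenyl)methyl]-3,5-dihydroxy-4-methyl-4-(3-methylbut-2-en-1-yl)cyclohexa-2,5-dien-1-one (CNP0108719.1) | CCCCCC(=O)C1=C(O)[C@@](C)(CC=C(C)C)C(O)=C(Cc2c(OC)cc(O)c(C(=O)CCCCC)c2O)C1=O | target

**Summary**
Total step count: 5. Longest linear sequence: 3 steps (5 → 6 → 8 → 11, or 1 → 3 → 4 → 11).

Steps most likely to fail:

1. Step 4. The risks are prenylation at the free ring CH or on oxygen, a second prenylation of 8, and insufficient enantiomeric excess. Fallback: racemic alkylation followed by classical resolution. It sets out from 6, which is alkylated under the classical acylfilicinic-acid conditions (prenyl bromide 1.0 equiv, NaOMe 2.5 equiv, MeOH, 0 °C) to racemic 2-hexanoyl-3,5-dihydroxy-4-methyl-4-(3-methylbut-2-en-1-yl)cyclohexa-2,5-dien-1-one F1. This strongly acidic triketone is combined with the enantiomer of 1-phenylethylamine (1.0 equiv, EtOAc/EtOH) that crystallises with 8, and the less soluble 1-phenylethylammonium salt of 8 F2 is recrystallised to constant rotation. The 1-phenylethylammonium salt of the (4R)-antipode F3 stays in the mother liquor. Acidification of the crystalline salt with 1 M HCl and extraction returns the route to 8.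

2. Step 5. The risks are the ring A–CH2–ring A homodimer, a second alkylation of ring B, and loss of precious chiral 8. Fallback: the polarity of the coupling is reversed. It sets out from 4, which is aminomethylated with Eschenmoser's salt (0.8 equiv, CH2Cl2, rt, excess 4 recovered) to the isolated Mannich base 1-{3-[(dimethylamino)methyl]-2,6-dihydroxy-4-methoxyphenyl}hexan-1-one F4. Heating this with 8 (1.0 equiv, dioxane, 90 °C) expels dimethylamine to an ortho-quinone methide of ring B, which is captured by the enolic carbon C6 of 8, so the route is rejoined directly at 11.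

3. Step 2. The risk is a mixture of mono- and dimethyl ethers. Fallback: over-methylation followed by chelation-directed unmasking. It sets out from 3, which is exhaustively methylated (Me2SO4 4 equiv, K2CO3, acetone, reflux) to 1-(2,4,6-trimethoxyphenyl)hexan-1-one F5. AlCl3 (4 equiv, chlorobenzene, 80 °C) then cleaves only the two methoxy groups ortho to the ketone, which coordinate aluminium through the carbonyl, and the route is rejoined at 4.

**Further compounds**
F1 | step 4 | racemic 2-hexanoyl-3,5-dihydroxy-4-methyl-4-(3-methylbut-2-en-1-yl)cyclohexa-2,5-dien-1-one | CCCCCC(=O)C1=C(O)C(C)(CC=C(C)C)C(O)=CC1=O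
F2 | step 4 | 1-phenylethylammonium salt of 8 (configuration of the amine not encoded in the SMILES of F2 and F3) | CCCCCC(=O)C1=C([O-])[C@@](C)(CC=C(C)C)C(O)=CC1=O.CC([NH3+])c1ccccc1
F3 | step 4 | 1-phenylethylammonium salt of the (4R)-antipode of 8 | CCCCCC(=O)C1=C([O-])[C@](C)(CC=C(C)C)C(O)=CC1=O.CC([NH3+])c1ccccc1
F4 | step 5 | 1-{3-[(dimethylamino)methyl]-2,6-dihydroxy-4-methoxyphenyl}hexan-1-one | CCCCCC(=O)c1c(O)cc(OC)c(CN(C)C)c1O
F5 | step 2 | 1-(2,4,6-trimethoxyphenyl)hexan-1-one | CCCCCC(=O)c1c(OC)cc(OC)cc1OC
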